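**Assumptions.** Cembrane numbering is used throughout: C1 is the ring-fusion CH bearing acrylate carbon C15, C2 is the lactone O–CH, C6 is CHOAc and C14 is CHOH. The SMILES decodes as 1S,2S,6S,14S, with a trans-fused lactone and 3E,7E,11E olefins. Chiral catalysts and ligands are treated as purchased and are not counted as steps.

## Retrosynthetic overview

1. The default is avoided: C1–C2 closure of a 2-(bromomethyl)acrylate onto an aldehyde (Barbier/NHK), or RCM followed by late α-methylenation.
2. The lactone is built last. The α-methylene lactone comes from a Horner–Wadsworth–Emmons (HWE) reaction with CH2O on an α-phosphono-lactone. That lactone comes from a C2–O-tethered phosphonoacetate carbanion opening a trans C1/C14 epoxide at C1, which inverts C1 and frees the 14-OH.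
3. The epoxide comes from a group-selective, matched Sharpless epoxidation of a macrocyclic bis-allylic alcohol.
4. The 14-membered ring comes from a catalytic asymmetric alkenylzinc macrocyclisation of an ω-alkynyl enal. This forms C1–C2, sets C2 and gives the E-C1=C14 olefin.
5. The ynal comes from an asymmetric vinylogous Mukaiyama aldol (C5–C6 bond, sets C6, gives E-C3=C4) on an enynal made from geranyl acetate and TMS-acetylene. Ring order: carbocycle, then oxirane, then γ-lactone.

## Route

**Step 1**
Reactants: 1, geranyl acetate
Product: 2, (2E,6E)-8-hydroxy-3,7-dimethylocta-2,6-dien-1-yl acetate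
Conditions: SeO2 (0.1 equiv), t-BuOOH, salicylic acid (cat.), CH2Cl2, 0 °C→rt; then NaBH4, MeOH, 0 °C
Reagents that add atoms: tert-butyl hydroperoxide, CC(C)(C)OO (supplies the O atom, relayed by catalytic SeO2, O=[Se]=O)
Why: SeO2/TBHP allylic oxidation (ene then [2,3] shift) hits only the E-methyl of the electron-rich distal olefin, because the olefin next to the acetate is deactivated.

**Step 2**
Reactants: 2
Product: 3, (2E,6E)-8-bromo-3,7-dimethylocta-2,6-dien-1-yl acetate
Conditions: CBr4, PPh3, CH2Cl2, 0 °C
Reagents that add atoms: carbon tetrabromide, BrC(Br)(Br)Br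
Why: The Appel reaction displaces the primary allylic alcohol by SN2 without allylic shift, and the acetate is inert.

**Step 3**
Reactants: 3; 4, trimethylsilylacetylene
Product: 5, (2E,6E)-3,7-dimethyl-10-(trimethylsilyl)deca-2,6-dien-9-yn-1-yl acetate
Conditions: CuI, NaI, K2CO3, DMF, rt
Reagents that add atoms: trimethylsilylacetylene, C#C[Si](C)(C)C
Why: Cu(I)-acetylide/allyl halide sp–sp3 coupling attacks the primary carbon, forming C13–C14 with the E geometry kept, and the carbonate base spares the acetate and the C–Si bond.

**Step 4**
Reactants: 5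
Product: 6, (2E,6E)-3,7-dimethyldeca-2,6-dien-9-yn-1-ol
Conditions: K2CO3, MeOH, 0 °C→rt
Reagents that add atoms: none
Why: Methanolysis removes the acetate (transesterification) and the alkynyl TMS (protiodesilylation) in one operation, and it is too mild to isomerise the skipped enyne.

**Step 5**
Reactants: 6
Product: 7, (2E,6E)-3,7-dimethyldeca-2,6-dien-9-ynal
Conditions: MnO2, CH2Cl2, rt
Reagents that add atoms: none
Why: MnO2 allylic oxidation gives the geranial-type enal without E/Z erosion and leaves the alkyne untouched.

**Step 6**
Reactants: 8, methyl 3-methylbut-2-enoate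
Product: 9, 1-(tert-butyldimethylsilyloxy)-1-methoxy-3-methylbuta-1,3-diene
Conditions: LDA, THF/DMPU, −78 °C; TBSCl
Reagents that add atoms: TBSCl, CC(C)(C)[Si](C)(C)Cl
Why: Kinetic γ-deprotonation followed by O-silylation gives the silyl dienol ether needed for the vinylogous aldol.

**Step 7**
Reactants: 7; 9
Product: 10, methyl (2E,5S,6E,10E)-5-hydroxy-3,7,11-trimethyltetradeca-2,6,10-trien-13-ynoate
Conditions: SiCl4 (1.5 equiv), (S,S)-Denmark bisphosphoramide (5 mol %), i-Pr2NEt (0.2 equiv), CH2Cl2, −78 °C; aq KF/NaHCO3
Reagents that add atoms: none beyond 9 (the TBS group and SiCl4 are lost on work-up)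
Why: This catalytic enantioselective vinylogous Mukaiyama aldol (Lewis-base-activated SiCl4, open transition state) is γ-selective with conjugated aldehydes and forms C5–C6 together with the E-C3=C4 enoate (any Z isomer lactonises and is separated); Si-face attack sets 6S, using the antipode of the (R,R) catalyst taken to be Re-selective, with the sense to be confirmed by Mosher analysis.

**Step 8**
Reactants: 10
Product: 11, (2E,5S,6E,10E)-3,7,11-trimethyltetradeca-2,6,10-trien-13-yne-1,5-diol
Conditions: DIBAL-H (3.5 equiv), CH2Cl2, −78 °C
Reagents that add atoms: none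
Why: DIBAL-H reduces the enoate 1,2 to the allylic alcohol, and at −78 °C the alkyne and olefins are untouched.

**Step 9**
Reactants: 11
Product: 12, (2E,5S,6E,10E)-5-hydroxy-3,7,11-trimethyltetradeca-2,6,10-trien-13-ynal
Conditions: TEMPO (10 mol %), PhI(OAc)2 (1.1 equiv), CH2Cl2, 0 °C→rt
Reagents that add atoms: none
Why: The oxoammonium (TEMPO/BAIB) oxidation is strongly selective for primary over secondary alcohols, so only C2 is oxidised and the C6 carbinol survives.

**Step 10**
Reactants: 12
Product: 13, (2E,5S,6E,10E)-5-acetoxy-3,7,11-trimethyltetradeca-2,6,10-trien-13-ynal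
Conditions: Ac2O, pyridine, CH2Cl2, 0 °C
Reagents that add atoms: acetic anhydride, CC(=O)OC(C)=O
Why: This acylation installs the acetate of the natural product, which then acts as the only protecting group, and cold weak base avoids vinylogous E1cB loss of acetate.

**Step 11 (key macrocyclisation)**
Reactants: 13
Product: 14, (1R,2E,5S,6E,10E,13E)-5-acetoxy-3,7,11-trimethylcyclotetradeca-2,6,10,13-tetraen-1-ol (cembrane: 2R-OH, 6S-OAc, E-C1=C14)
Conditions: Cy2BH (1.05 equiv), toluene, 0 °C, 1 h; then syringe pump over 6 h into Et2Zn (2 equiv), (+)-DAIB (10 mol %), toluene, 0 °C, final 2 mM; aq NH4Cl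
Reagents that add atoms: none (H only)
Why: In this Oppolzer-type asymmetric alkenylzinc macrocyclisation, Cy2BH syn-hydroborates only the terminal alkyne, B→Zn exchange gives an E-alkenylzinc, and this adds intramolecularly to the enal, with (+)-DAIB directing Re-face attack (the mirror of the (−)-DAIB/Si rule) to give 2R, which has the same spatial arrangement as 2S in the target.

**Step 12**
Reactants: 14
Product: 15, (1S,2S,6S,14S)-6-acetoxy-1,14-epoxide of 14 (trans-epoxide, erythro to the 2-OH; the C2 descriptor changes only through CIP priorities)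
Conditions: Ti(Oi-Pr)4 (1.0 equiv), L-(+)-DIPT (1.2 equiv), t-BuOOH (2 equiv), 4 Å MS, CH2Cl2, −20 °C
Reagents that add atoms: tert-butyl hydroperoxide, CC(C)(C)OO
Why: This is Sharpless epoxidation in its divinyl-carbinol group-selective mode: with L-(+)-tartrate, C1=C14 is the matched olefin of this carbinol and gives the erythro (1S,14S)-epoxide, C3=C4 is mismatched and A1,3-strained, and the non-allylic-alcohol olefins are inert to Ti/TBHP.

**Step 13**
Reactants: 15; 16, diethylphosphonoacetic acid
Product: 17, the 2-O-(diethylphosphonoacetyl) ester of 15 (1R,2S,6S,14S; the C1 descriptor changes by CIP only)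
Conditions: EDC·HCl, DMAP (cat.), CH2Cl2, 0 °C→rt
Reagents that add atoms: diethylphosphonoacetic acid, OC(=O)CP(=O)(OCC)OCC
Why: Steglich-type esterification under neutral conditions avoids Payne migration, retains C2, and leaves the epoxide and acetate intact.

**Step 14 (key lactone annulation)**
Reactants: 17
Product: 18, (1S,2S,6S,14S)-6-acetoxy-15-(diethoxyphosphoryl)-14-hydroxy-cembra-3E,7E,11E-trien-16,2-olide (a C15 epimer mixture, which does not matter)
Conditions: NaH (1.0 equiv), THF, 0→45 °C; AcOH quench
Reagents that add atoms: none
Why: Proposed new method: the phosphonate-stabilised carbanion sits four atoms from C1, and in the erythro isomer O2 can lie anti to the oxirane oxygen while C3 and C14 are also anti, so rear-side 5-exo-tet SN2 attack at C1 forms C1–C15 with inversion (1S, trans fusion) and releases the untouched C14–O (14S), after which proton transfer from C15–H parks the product as its enolate; because the exocyclic P=O carries the charge, the closure behaves as enolexo rather than the disfavoured 5-enolendo mode, and the closest known types are Stork epoxy-carbanion cyclisation, 5-exo C-2 opening of 2,3-epoxy alcohols by O-tethered carbamates, and 5-exo cyclisation of phosphonoacetamides to α-phosphono-γ-lactams.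

**Step 15**
Reactants: 18; 19, formaldehyde
Product: 20, kericembrenolide D
Conditions: K2CO3, MeOH-free aq HCHO (from paraformaldehyde), THF, 0 °C, 20 min (can be telescoped with Step 14)
Reagents that add atoms: formaldehyde, C=O
Why: The HWE methylenation of the α-phosphono-lactone removes only the irrelevant C15 stereocentre, and a short, cold, methanol-free reaction protects the acetate and avoids translactonisation to O14.

## Compound list

| No. | Name | SMILES | Role |
|---|---|---|---|
| 1 | geranyl acetate | CC(C)=CCC/C(C)=C/COC(C)=O | starting material |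
| 2 | 8-hydroxygeranyl acetate | OC/C(C)=C/CC/C(C)=C/COC(C)=O | intermediate |
| 3 | 8-bromogeranyl acetate | BrC/C(C)=C/CC/C(C)=C/COC(C)=O | intermediate |
| 4 | trimethylsilylacetylene | C#C[Si](C)(C)C | starting material |
| 5 | TMS-enyne acetate | C[Si](C)(C)C#CC/C(C)=C/CC/C(C)=C/COC(C)=O | intermediate |
| 6 | (2E,6E)-3,7-dimethyldeca-2,6-dien-9-yn-1-ol | C#CC/C(C)=C/CC/C(C)=C/CO | intermediate |
| 7 | (2E,6E)-3,7-dimethyldeca-2,6-dien-9-ynal | C#CC/C(C)=C/CC/C(C)=C/C=O | intermediate |
| 8 | methyl 3-methylbut-2-enoate | COC(=O)C=C(C)C | starting material |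
| 9 | silyl dienol ether | COC(O[Si](C)(C)C(C)(C)C)=CC(C)=C | intermediate |
| 10 | (5S)-δ-hydroxy enoate | C#CC/C(C)=C/CC/C(C)=C/[C@@H](O)C/C(C)=C/C(=O)OC | intermediate |
| 11 | (5S)-1,5-diol | C#CC/C(C)=C/CC/C(C)=C/[C@@H](O)C/C(C)=C/CO | intermediate |
| 12 | (5S)-hydroxy enal | C#CC/C(C)=C/CC/C(C)=C/[C@@H](O)C/C(C)=C/C=O | intermediate |
| 13 | (5S)-acetoxy ynal | C#CC/C(C)=C/CC/C(C)=C/[C@@H](OC(C)=O)C/C(C)=C/C=O | intermediate |
| 14 | macrocyclic bis-allylic alcohol | O[C@H]1/C=C(\C)C[C@H](OC(C)=O)/C=C(\C)CC/C=C(\C)C/C=C/1 | intermediate |
| 15 | 1,14-epoxy alcohol | O[C@H]1/C=C(\C)C[C@H](OC(C)=O)/C=C(\C)CC/C=C(\C)C[C@@H]2O[C@@H]12 | intermediate |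
| 16 | diethylphosphonoacetic acid | OC(=O)CP(=O)(OCC)OCC | starting material |
| 17 | epoxy phosphonoacetate | CCOP(=O)(OCC)CC(=O)O[C@H]1/C=C(\C)C[C@H](OC(C)=O)/C=C(\C)CC/C=C(\C)C[C@@H]2O[C@@H]12 | intermediate |
| 18 | α-phosphono-lactone | CCOP(=O)(OCC)C1C(=O)O[C@H]2/C=C(\C)C[C@H](OC(C)=O)/C=C(\C)CC/C=C(\C)C[C@H](O)[C@H]12 | intermediate |
| 19 | formaldehyde | C=O | starting material |
| 20 | kericembrenolide D | C=C1C(=O)O[C@H]2/C=C(\C)C[C@H](OC(C)=O)/C=C(\C)CC/C=C(\C)C[C@H](O)[C@H]12 | target |

## Step count

- Total steps: 15.
- Longest linear sequence: 14 (Steps 1–5 and 7–15, from geranyl acetate).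

## Steps most likely to fail

1. **Step 14, tethered carbanion/epoxide closure.** The risks are ester-tether geometry, the partly enolendo character of the closure, and attack of O14 on phosphorus.
   - Fallback: drop the tether. Open epoxy alcohol 15 at C1 with an ethynyl-aluminate (hydroxyl-directed C-2-selective opening, same inversion) to give the 1-ethynyl-2,14-diol.
   - Then build C16 and the exocyclic methylene by Pd-catalysed cyclocarbonylation of the homopropargylic alcohol under CO.
2. **Step 11, alkenylzinc macrocyclisation onto an enal.** The risks are oligomerisation, ethyl transfer and enal reduction.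
   - Fallback: hydrozirconate and iodinate diol 11 to the E-vinyl iodide, carry out Steps 9–10, and close the ring by Ni/Cr (NHK) coupling.
   - Step 12 then serves as a kinetic resolution of the C2 epimers, because only the 2R isomer is epoxidised at C1=C14.
3. **Step 12, group selectivity between the disubstituted and trisubstituted allylic olefins.**
   - Fallback: install the epoxide before ring closure, where no competing olefin exists. Hydroxymethylate the alkyne, reduce with Red-Al to the primary E-allylic alcohol, run a standard AE, and oxidise to the epoxy-aldehyde.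
   - Then close the ring at C2–C3 by NHK with a C3 vinyl iodide, made by asymmetric propargylation of enal 7 followed by Zr-catalysed carboalumination/iodination.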